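**Strategy.** The route rests on cutting the 1,2-dioxolane (O1–O2–C3–C4–C5, C3 bearing the acetic acid arm) at C4–C3 and O1–C5. This is a (3+2) annulation of a peroxycarbenium ion (C3–O2–O1, carrying the methyl group and the acetate arm) with a 1,1-disubstituted alkene (C4=C5, carrying the side chain). It exploits the unsubstituted C4 methylene flanked by two oxygen-bearing quaternary carbons: one operation makes the ring and both quaternary stereocentres, and the peroxide arrives late. The precursors are the triethylsilyl peroxyketal of methyl acetoacetate and a triene from (R)-citronellic acid that lacks only the phenyl group, which is added afterwards by cross-metathesis with styrene.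

Key step: step 9

Remark: locants are O1–O2–C3–C4–C5 for the ring and C1'–C10' for the side chain counted from the ring; IDPi is the imidodiphosphorimidate Brønsted acid HN[P(=NSO2CF3)(O2C20H10Ar2)]2 built from two 3,3'-Ar2-1,1'-bi-2-naphthol units of the same configuration, Ar = 3,5-(CF3)2C6H3, and the enantiomer that gives the 3R series is the one used.

Step 1
Reactants: 1 (R)-citronellic acid [(3R)-3,7-dimethyloct-6-enoic acid]
Product: 3 (4R)-4,8-dimethylnon-7-en-2-one, via dilithium geminal diolate 2 (not isolated)
Conditions: MeLi (2.2 equiv), Et2O, 0 °C to rt; inverse quench into cold 1 M HCl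
Reagents that add atoms: methyllithium, [Li]C
Why: Ketone synthesis from a carboxylic acid and an organolithium: the second equivalent of MeLi adds to the lithium carboxylate to give the dilithium geminal diolate 2, which cannot collapse to the ketone before the acidic quench, so over-addition is held back, and the stereocentre (β to the carbonyl) is not touched.

Step 2
Reactants: 3 (4R)-4,8-dimethylnon-7-en-2-one
Product: 4 (4R)-4-methyl-6-oxoheptanal
Conditions: O3, CH2Cl2/MeOH (4:1), −78 °C; then Me2S, −78 °C to rt
Reagents that add atoms: ozone, [O-][O+]=O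
Why: Ozonolysis with reductive work-up cleaves the only C=C bond of 3 to the aldehyde and acetone, while the ketone and the non-epimerisable stereocentre are unaffected.

Step 3
Reactants: 5 5-bromopent-1-ene; 6 1-phenyl-1H-tetrazole-5-thiol
Product: 7 5-(pent-4-en-1-ylsulfanyl)-1-phenyl-1H-tetrazole
Conditions: K2CO3, acetone, rt
Reagents that add atoms: none
Why: SN2 S-alkylation of the soft tetrazolethiolate by the primary bromide.

Step 4
Reactants: 7 5-(pent-4-en-1-ylsulfanyl)-1-phenyl-1H-tetrazole
Product: 8 5-(pent-4-en-1-ylsulfonyl)-1-phenyl-1H-tetrazole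
Conditions: 30% aq H2O2, (NH4)6Mo7O24·4H2O (10 mol %), EtOH, 0 °C to rt
Reagents that add atoms: hydrogen peroxide, OO
Why: Molybdate-catalysed oxidation with H2O2 takes the sulfide to the sulfone and leaves an unactivated terminal alkene unepoxidised.

Step 5
Reactants: 8 5-(pent-4-en-1-ylsulfonyl)-1-phenyl-1H-tetrazole; 4 (4R)-4-methyl-6-oxoheptanal
Product: 10 (4R,7E)-4-methyldodeca-7,11-dien-2-one, via potassium sulfonyl carbanion 9 (not isolated)
Conditions: KN(SiMe3)2 (1.0 equiv), DME, −78 °C, 20 min; then 4, −78 °C to rt
Reagents that add atoms: none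
Why: Julia–Kocienski olefination: carbanion 9 adds to the aldehyde of 4 (far more electrophilic than the methyl ketone at −78 °C), and Smiles rearrangement followed by loss of SO2 and the tetrazololate gives the alkene, the E geometry following from the usual preference of 1-phenyltetrazolyl sulfones with a potassium counter-ion in DME for unbranched partners.

Step 6
Reactants: 10 (4R,7E)-4-methyldodeca-7,11-dien-2-one
Product: 11 (4R,7E)-2,4-dimethyldodeca-1,7,11-triene
Conditions: Ph3PCH3Br, KOtBu, THF, 0 °C to rt
Reagents that add atoms: methyltriphenylphosphonium bromide, C[P+](c1ccccc1)(c1ccccc1)c1ccccc1.[Br-]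
Why: Wittig methylenation of the methyl ketone with the non-stabilised ylide gives the 1,1-disubstituted alkene without touching the E alkene or the stereocentre, which is β to the carbonyl and cannot epimerise.

Step 7
Reactants: 12 methyl 3-methylbut-3-enoate
Product: 14 methyl 3-hydroperoxy-3-methoxybutanoate (racemic), via carbonyl oxide 13 (not isolated)
Conditions: O3, CH2Cl2/MeOH (1:1), −78 °C; N2 purge; concentrated cold behind a shield and used crude
Reagents that add atoms: ozone, [O-][O+]=O; methanol, CO
Why: Ozonolysis of a 1,1-disubstituted alkene in methanol: the primary ozonide should fragment mainly to formaldehyde and the more substituted carbonyl oxide 13, which methanol captures as the α-methoxy hydroperoxide, and the new stereocentre is of no consequence because it becomes planar in step 9.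

Step 8
Reactants: 14 methyl 3-hydroperoxy-3-methoxybutanoate
Product: 15 methyl 3-methoxy-3-[(triethylsilyl)peroxy]butanoate (racemic)
Conditions: Et3SiCl, imidazole, DMF, 0 °C
Reagents that add atoms: chlorotriethylsilane, CC[Si](Cl)(CC)CC
Why: Silylation of the hydroperoxide oxygen under mild base gives the triethylsilyl peroxide, whose silyl group keeps the peroxide intact on ionisation and leaves as the cation after ring closure.

Step 9
Reactants: 15 methyl 3-methoxy-3-[(triethylsilyl)peroxy]butanoate; 11 (4R,7E)-2,4-dimethyldodeca-1,7,11-triene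
Product: 18 methyl 2-[(3R,5R)-3,5-dimethyl-5-[(2R,5E)-2-methyldeca-5,9-dien-1-yl]-1,2-dioxolan-3-yl]acetate, via peroxycarbenium ion 16 (not isolated), via tertiary carbocation 17 (not isolated)
Conditions: 15 (1.5 equiv), IDPi (5 mol %, its enantiomer chosen for 3R), 4 Å molecular sieves, CH2Cl2, −78 to −60 °C; Et3N quench
Reagents that add atoms: none
Why: Proposed new method: the acid (after the first turnover its triethylsilylated form) removes the methoxy group of 15 to give peroxycarbenium ion 16 as an ion pair with the confined chiral IDPi anion; the CH2 terminus of the 1,1-disubstituted alkene of 11 attacks C3 of 16 (Markovnikov) to give tertiary carbocation 17, whose silylated peroxide oxygen collapses onto C5 and releases Et3Si+, which ionises the next molecule of 15 and leaves Et3SiOMe, so the acid is needed only in catalytic amount. The closest known reaction type is the (3+2) annulation of triethylsilyl peroxyketals with alkenes promoted by stoichiometric SnCl4 or TiCl4, merged here with silylium-based asymmetric counteranion-directed catalysis as practised on oxocarbenium ions from ketones, aldehydes and acetals; peroxycarbenium ions have not been used in this way. The one ring formed, the 1,2-dioxolane, is closed in two stages, intermolecular C4–C3 bond formation followed by five-membered ring closure through collapse of the C5 cation with O1 of the silyl peroxide. C3 is set in the C–C bond formation by the chiral anion, which has to tell the methyl from the CH2CO2Me group on the planar cation as such anions do for methyl against CH2R in ketone-derived cations, and C5 is set in the ring closure, where an envelope transition state with the two larger groups (the CH2CO2Me arm at C3 and the C1' chain at C5) pseudo-equatorial puts both methyl groups on one face (cis), the distant C2' centre being a bystander. The step needs chemoselectivity for the 1,1-disubstituted alkene over the E-1,2-disubstituted and monosubstituted alkenes of 11, secured by the tertiary against secondary carbocation each would give, and it needs O1 to capture cation 17 faster than the C5'=C6' alkene can, for which the short five-membered closure by the adjacent peroxide is relied on.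

Step 10
Reactants: 18 methyl 2-[(3R,5R)-3,5-dimethyl-5-[(2R,5E)-2-methyldeca-5,9-dien-1-yl]-1,2-dioxolan-3-yl]acetate; 19 styrene
Product: 20 methyl 2-[(3R,5R)-3,5-dimethyl-5-[(2R,5E,9E)-2-methyl-10-phenyldeca-5,9-dien-1-yl]-1,2-dioxolan-3-yl]acetate
Conditions: 19 (5 equiv), second-generation Grubbs catalyst RuCl2(=CHPh)(PCy3)(H2IMes) (5 mol %), CH2Cl2, 40 °C
Reagents that add atoms: none
Why: Olefin cross-metathesis: the monosubstituted alkene of 18 should react far faster than the internal 1,2-disubstituted one, styrene in excess gives the conjugated E-styrene with loss of ethylene, and the di-tertiary dialkyl peroxide is inert to the ruthenium carbene.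

Step 11
Reactants: 20 methyl 2-[(3R,5R)-3,5-dimethyl-5-[(2R,5E,9E)-2-methyl-10-phenyldeca-5,9-dien-1-yl]-1,2-dioxolan-3-yl]acetate
Product: 22 2-[(3R,5R)-3,5-dimethyl-5-[(2R,5E,9E)-2-methyl-10-phenyldeca-5,9-dien-1-yl]-1,2-dioxolan-3-yl]acetic acid, via lithium carboxylate 21 (not isolated)
Conditions: LiOH·H2O (3 equiv), THF/MeOH/H2O (3:1:1), 0 °C to rt; then 1 M HCl to pH 3
Reagents that add atoms: lithium hydroxide, [Li+].[OH-]
Why: Saponification: hydroxide adds to the ester carbonyl much faster than it removes the α-proton, so the β-peroxide is not expelled, and the di-tertiary peroxide has no α-hydrogen for a Kornblum–DeLaMare fragmentation, so the three stereocentres and both E alkenes are kept.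

**Compound list**

1 | (3R)-3,7-dimethyloct-6-enoic acid [(R)-citronellic acid] | C[C@H](CCC=C(C)C)CC(=O)O | starting material
2 | dilithium (4R)-4,8-dimethylnon-7-ene-2,2-diolate | C[C@H](CCC=C(C)C)CC(C)([O-])[O-].[Li+].[Li+] | intermediate
3 | (4R)-4,8-dimethylnon-7-en-2-one | C[C@H](CCC=C(C)C)CC(C)=O | intermediate
4 | (4R)-4-methyl-6-oxoheptanal | C[C@H](CCC=O)CC(C)=O | intermediate
5 | 5-bromopent-1-ene | C=CCCCBr | starting material
6 | 1-phenyl-1H-tetrazole-5-thiol | Sc1nnnn1-c1ccccc1 | starting material
7 | 5-(pent-4-en-1-ylsulfanyl)-1-phenyl-1H-tetrazole | C=CCCCSc1nnnn1-c1ccccc1 | intermediate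
8 | 5-(pent-4-en-1-ylsulfonyl)-1-phenyl-1H-tetrazole | C=CCCCS(=O)(=O)c1nnnn1-c1ccccc1 | intermediate
9 | potassium salt of the α-sulfonyl carbanion of 8 | [K+].C=CCC[CH-]S(=O)(=O)c1nnnn1-c1ccccc1 | intermediate
10 | (4R,7E)-4-methyldodeca-7,11-dien-2-one | C[C@H](CC/C=C/CCC=C)CC(C)=O | intermediate
11 | (4R,7E)-2,4-dimethyldodeca-1,7,11-triene | C[C@H](CC/C=C/CCC=C)CC(C)=C | intermediate
12 | methyl 3-methylbut-3-enoate | C=C(C)CC(=O)OC | starting material
13 | carbonyl oxide of methyl acetoacetate (O-oxide at the ketone carbon) | CC(CC(=O)OC)=[O+][O-] | intermediate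
14 | methyl 3-hydroperoxy-3-methoxybutanoate (racemic) | COC(C)(CC(=O)OC)OO | intermediate
15 | methyl 3-methoxy-3-[(triethylsilyl)peroxy]butanoate (racemic) | COC(C)(CC(=O)OC)OO[Si](CC)(CC)CC | intermediate
16 | peroxycarbenium ion MeC(=O+–OSiEt3)CH2CO2Me (cation of the ion pair with the catalyst anion) | CC(CC(=O)OC)=[O+]O[Si](CC)(CC)CC | intermediate
17 | C5 carbocation of methyl (3R,7R,10E)-3,5,7-trimethyl-3-[(triethylsilyl)peroxy]pentadeca-10,14-dienoate | C[C@H](CC/C=C/CCC=C)C[C+](C)C[C@](C)(CC(=O)OC)OO[Si](CC)(CC)CC | intermediate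
18 | methyl 2-[(3R,5R)-3,5-dimethyl-5-[(2R,5E)-2-methyldeca-5,9-dien-1-yl]-1,2-dioxolan-3-yl]acetate | C[C@H](CC/C=C/CCC=C)C[C@]1(C)C[C@](C)(CC(=O)OC)OO1 | intermediate
19 | styrene | C=Cc1ccccc1 | starting material
20 | methyl 2-[(3R,5R)-3,5-dimethyl-5-[(2R,5E,9E)-2-methyl-10-phenyldeca-5,9-dien-1-yl]-1,2-dioxolan-3-yl]acetate | C[C@H](CC/C=C/CC/C=C/c1ccccc1)C[C@]1(C)C[C@](C)(CC(=O)OC)OO1 | intermediate
21 | lithium 2-[(3R,5R)-3,5-dimethyl-5-[(2R,5E,9E)-2-methyl-10-phenyldeca-5,9-dien-1-yl]-1,2-dioxolan-3-yl]acetate | C[C@H](CC/C=C/CC/C=C/c1ccccc1)C[C@]1(C)C[C@](C)(CC(=O)[O-])OO1.[Li+] | intermediate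
22 | 2-[(3R,5R)-3,5-dimethyl-5-[(2R,5E,9E)-2-methyl-10-phenyldeca-5,9-dien-1-yl]-1,2-dioxolan-3-yl]acetic acid | C[C@H](CC/C=C/CC/C=C/c1ccccc1)C[C@]1(C)C[C@](C)(CC(=O)O)OO1 | target

**Step count and risks**

Total step count: 11. Longest linear sequence: 7 steps (steps 1, 2, 5, 6, 9, 10, 11).

Steps most likely to fail:

1. Step 9 (proposed new method). The chiral anion may not discriminate the two faces of the planar ion 16 well enough, silyl transfer may not turn the acid over, or 16 may lose a proton to a vinyl peroxide before the alkene attacks. The cis preference in the ring closure may also be modest, but the trans isomer is a ring diastereomer that silica gel should remove. The fallback uses known chemistry, sets out from 15 and 11 and comes back at 18. The annulation is run in its established form with stoichiometric SnCl4 (CH2Cl2, −78 °C). This makes the same two bonds but offers no control of the absolute sense, so the stereochemical decision moves from the bond-forming event to a separation in which the C2' centre of 11 acts as the resolving element. Besides 18, the mixture should contain methyl 2-[(3S,5S)-3,5-dimethyl-5-[(2R,5E)-2-methyldeca-5,9-dien-1-yl]-1,2-dioxolan-3-yl]acetate F1, methyl 2-[(3S,5R)-3,5-dimethyl-5-[(2R,5E)-2-methyldeca-5,9-dien-1-yl]-1,2-dioxolan-3-yl]acetate F2 and methyl 2-[(3R,5S)-3,5-dimethyl-5-[(2R,5E)-2-methyldeca-5,9-dien-1-yl]-1,2-dioxolan-3-yl]acetate F3. The trans compounds F2 and F3 should be removed on silica gel, and 18 parted from F1 by preparative HPLC on a chiral stationary phase.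

2. Step 10. Secondary metathesis at the internal C5'=C6' alkene may compete with reaction at the terminal alkene, truncating the chain or scrambling the E geometry. The fallback sets out from 4 (with 8, 15 and 19 as before) and comes back at 20; it introduces the styrene on a fragment that has no other alkene. Double Wittig methylenation of 4 (excess Ph3PCH3Br/KOtBu, THF) should give (4R)-2,4-dimethylocta-1,7-diene F4. Annulation of F4 with 15 under the conditions of step 9 (or of its fallback) should give methyl 2-[(3R,5R)-3,5-dimethyl-5-[(2R)-2-methylhex-5-en-1-yl]-1,2-dioxolan-3-yl]acetate F5, the vinyl group being too poor a nucleophile to interfere. Ozonolysis (O3, CH2Cl2/MeOH, −78 °C; Me2S) should give methyl 2-[(3R,5R)-3,5-dimethyl-5-[(2R)-2-methyl-5-oxopentyl]-1,2-dioxolan-3-yl]acetate F6. Separately, cross-metathesis of 8 with 19 (second-generation Grubbs catalyst RuCl2(=CHPh)(PCy3)(H2IMes), CH2Cl2, 40 °C) should give 1-phenyl-5-{[(4E)-5-phenylpent-4-en-1-yl]sulfonyl}-1H-tetrazole F7. Julia–Kocienski olefination of premetalated F7 (KN(SiMe3)2, DME, −78 °C) with F6 then gives 20. The price is one more step and a carbanion in the presence of the β-peroxy ester.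

3. Step 5. Carbanion 9 may attack or enolise the methyl ketone of 4 alongside the aldehyde, and E selectivity may be incomplete with no later chance to correct it. The fallback sets out from 3 and comes back at 11, by-passing 4 and 10, so that the olefination meets a single carbonyl group. Wittig methylenation of 3 (Ph3PCH3Br, KOtBu, THF) should give (4R)-2,4,8-trimethylnona-1,7-diene F8. mCPBA (1.0 equiv, CH2Cl2, 0 °C) should epoxidise the more electron-rich trisubstituted alkene selectively to 3-[(3R)-3,5-dimethylhex-5-en-1-yl]-2,2-dimethyloxirane F9 (epimers at the oxirane carbon). H5IO6 (THF/H2O, 0 °C) should cleave the epoxide to (4R)-4,6-dimethylhept-6-enal F10 and acetone. Julia–Kocienski olefination of 8 (KN(SiMe3)2, DME, −78 °C) with F10 then gives 11 directly.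

Further compounds
F1 | step 9 | methyl 2-[(3S,5S)-3,5-dimethyl-5-[(2R,5E)-2-methyldeca-5,9-dien-1-yl]-1,2-dioxolan-3-yl]acetate | C[C@H](CC/C=C/CCC=C)C[C@@]1(C)C[C@@](C)(CC(=O)OC)OO1
F2 | step 9 | methyl 2-[(3S,5R)-3,5-dimethyl-5-[(2R,5E)-2-methyldeca-5,9-dien-1-yl]-1,2-dioxolan-3-yl]acetate | C[C@H](CC/C=C/CCC=C)C[C@]1(C)C[C@@](C)(CC(=O)OC)OO1
F3 | step 9 | methyl 2-[(3R,5S)-3,5-dimethyl-5-[(2R,5E)-2-methyldeca-5,9-dien-1-yl]-1,2-dioxolan-3-yl]acetate | C[C@H](CC/C=C/CCC=C)C[C@@]1(C)C[C@](C)(CC(=O)OC)OO1
F4 | step 10 | (4R)-2,4-dimethylocta-1,7-diene | C[C@H](CCC=C)CC(C)=C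
F5 | step 10 | methyl 2-[(3R,5R)-3,5-dimethyl-5-[(2R)-2-methylhex-5-en-1-yl]-1,2-dioxolan-3-yl]acetate | C[C@H](CCC=C)C[C@]1(C)C[C@](C)(CC(=O)OC)OO1
F6 | step 10 | methyl 2-[(3R,5R)-3,5-dimethyl-5-[(2R)-2-methyl-5-oxopentyl]-1,2-dioxolan-3-yl]acetate | C[C@H](CCC=O)C[C@]1(C)C[C@](C)(CC(=O)OC)OO1
F7 | step 10 | 1-phenyl-5-{[(4E)-5-phenylpent-4-en-1-yl]sulfonyl}-1H-tetrazole | O=S(=O)(CCC/C=C/c1ccccc1)c1nnnn1-c1ccccc1
F8 | step 5 | (4R)-2,4,8-trimethylnona-1,7-diene | C[C@H](CCC=C(C)C)CC(C)=C
F9 | step 5 | 3-[(3R)-3,5-dimethylhex-5-en-1-yl]-2,2-dimethyloxirane (epimers at the oxirane carbon) | C[C@H](CCC1OC1(C)C)CC(C)=C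
F10 | step 5 | (4R)-4,6-dimethylhept-6-enal | C[C@H](CCC=O)CC(C)=C
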